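## Retrosynthetic overview

1. Numbering: daucane (C1 = CH3-bearing fusion carbon, C4 = isopropyl carbinol, C5 = fusion CH, C6 = ester carbon, C8 = olefinic C–CH3, C10 = allylic carbinol; β = face of the C1 methyl). The open chain uses farnesane numbering; its C1/C5/C6/C7/C10 become daucane C10/C6/C5/C1/C4.
2. 16 ⇐ 15 (Si–O cleavage) ⇐ 13 + 4-methoxybenzoyl chloride ⇐ 12 (hydroxyl-directed, anti-selective reduction of the C6 ketone).
3. 12 ⇐ acyclic diketone 9 in one flask: ring A (seven-membered) closes first through the farnesane C1–C7 bond, ring B (five-membered) second through the C6–C10 bond. This is the bond set and order of the farnesyl → carotyl cyclisation, run as a radical addition/enamine aldol cascade under a chiral amine.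
4. 9 ⇐ epoxide 8 by a 1,2-hydride shift ⇐ 7 ⇐ 6 ⇐ 5 ⇐ lactone 4 ⇐ geranial 1 + bromo ester 2 (vinylogous Reformatsky; the lactone ring fixes the 2Z olefin).

Assumption: 1 and 2 are bought as such, and for the amine of step 7 the enantiomer that gives the (1S) quaternary centre is meant.

## Route

Step 1
Reactants: 1 geranial; 2 ethyl 4-bromo-3-methylbut-2-enoate
Product: 4 rac-6-[(1E)-2,6-dimethylhepta-1,5-dien-1-yl]-4-methyl-5,6-dihydro-2H-pyran-2-one, via hydroxy ester 3 (not isolated)
Conditions: Zn dust (TMSCl-activated), THF, 45 °C; aq. NH4Cl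
Reagents that add atoms: none
Why: Vinylogous Reformatsky reaction: the zinc dienolate from 2 adds through its γ-carbon to the aldehyde only, and the Z-configured alkoxide 3 closes to the six-membered lactone, which fixes the 2Z geometry needed for ring A; the new carbinol centre is racemic and is erased in step 4.

Step 2
Reactants: 4 rac-6-[(1E)-2,6-dimethylhepta-1,5-dien-1-yl]-4-methyl-5,6-dihydro-2H-pyran-2-one
Product: 5 rac-(2Z,6E)-3,7,11-trimethyldodeca-2,6,10-triene-1,5-diol
Conditions: i-Bu2AlH (3.2 equiv), CH2Cl2, −78 → 0 °C; Rochelle salt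
Reagents that add atoms: none
Why: 1,2-Reduction of the α,β-unsaturated δ-lactone by i-Bu2AlH gives the allylic 1,5-diol without touching the C=C bonds, and the ring-derived Z geometry is kept.

Step 3
Reactants: 5 rac-(2Z,6E)-3,7,11-trimethyldodeca-2,6,10-triene-1,5-diol
Product: 6 rac-(2Z,6E)-1-[(tert-butyldimethylsilyl)oxy]-3,7,11-trimethyldodeca-2,6,10-trien-5-ol
Conditions: TBSCl (1.05 equiv), imidazole, CH2Cl2, −20 °C
Reagents that add atoms: tert-butyldimethylsilyl chloride, CC(C)(C)[Si](C)(C)Cl
Why: Chemoselective silylation: the unhindered primary allylic hydroxyl reacts much faster than the secondary hydroxyl next to a trisubstituted olefin.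

Step 4
Reactants: 6 rac-(2Z,6E)-1-[(tert-butyldimethylsilyl)oxy]-3,7,11-trimethyldodeca-2,6,10-trien-5-ol
Product: 7 (2Z,6E)-1-[(tert-butyldimethylsilyl)oxy]-3,7,11-trimethyldodeca-2,6,10-trien-5-one
Conditions: MnO2 (activated, 15 equiv), CH2Cl2, 20 °C
Reagents that add atoms: none
Why: MnO2 oxidises the allylic secondary alcohol to the E-enone under neutral conditions, leaving the silyl ether and the skipped Z-olefin untouched; the racemic centre disappears.

Step 5
Reactants: 7 (2Z,6E)-1-[(tert-butyldimethylsilyl)oxy]-3,7,11-trimethyldodeca-2,6,10-trien-5-one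
Product: 8 rac-(2Z,6E)-1-[(tert-butyldimethylsilyl)oxy]-9-(3,3-dimethyloxiran-2-yl)-3,7-dimethylnona-2,6-dien-5-one
Conditions: m-CPBA (1.0 equiv), NaHCO3, CH2Cl2, −20 °C
Reagents that add atoms: 3-chloroperbenzoic acid, OOC(=O)c1cccc(Cl)c1
Why: Prilezhaev epoxidation follows olefin nucleophilicity: the isolated trisubstituted 10,11-olefin reacts first, the 6,7-olefin being deactivated by the carbonyl and the 2,3-olefin by the allylic silyloxy group; the racemic epoxide centre is erased in step 6.

Step 6
Reactants: 8 rac-(2Z,6E)-1-[(tert-butyldimethylsilyl)oxy]-9-(3,3-dimethyloxiran-2-yl)-3,7-dimethylnona-2,6-dien-5-one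
Product: 9 (2Z,6E)-1-[(tert-butyldimethylsilyl)oxy]-3,7,11-trimethyldodeca-2,6-diene-5,10-dione
Conditions: Bi(O3SCF3)3 (2 mol %), CH2Cl2, 0 °C, 15 min
Reagents that add atoms: none
Why: Meinwald rearrangement: Lewis-acid opening at the tertiary C–O bond and a 1,2-hydride shift from C10 give the isopropyl ketone (the same 1,2-H shift that moves the charge to C4 in the biogenesis); the conjugated 6,7-olefin is too electron-poor for a competing cation–olefin cyclisation.

Step 7
Reactants: 9 (2Z,6E)-1-[(tert-butyldimethylsilyl)oxy]-3,7,11-trimethyldodeca-2,6-diene-5,10-dione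
Product: 12 (1S,4R,5R,10R)-10-[(tert-butyldimethylsilyl)oxy]-4-hydroxydauc-8-en-6-one, via iminium ion 10 (not isolated), via ring-A enamine 11 (not isolated)
Conditions: trans-2-(9H-carbazol-9-yl)cyclohexan-1-amine (20 mol %, whichever enantiomer gives the drawn configuration), PhCO2H (40 mol %), (n-Bu4N)4[W10O32] (5 mol %), MeCN–H2O 20:1, 390 nm LED, 25 °C, Ar
Reagents that add atoms: none
Why: Proposed new method: the primary amine condenses with the enone carbonyl (the isopropyl ketone is too hindered) to the 6E-iminium ion 10; photoexcited decatungstate abstracts the weakest and most hydridic C–H (allylic and α-silyloxy, chain C1); the 1-silyloxyallyl radical adds through C1 to the iminium β-carbon in a 7-endo closure (its other terminus could only close 5-endo, and addition to C=N or C=O is reversible); carbazole-relayed back electron transfer turns the α-iminyl radical cation into enamine 11, which attacks the isopropyl ketone in a 5-(enolexo) aldol and is hydrolysed, so ring A then ring B form in the order of the farnesyl-to-carotyl cyclisation; C1 (S) is set by the amine shielding one iminium face, C10 (R) because the silyloxy group sits exo on the allyl radical (away from C7) and so ends cis to the C2 arm, which is trans to the iminium carbon in the E-olefin, C4 (R) from the N–H···O=C hydrogen-bonded aldol transition state (hydroxyl cis to the C6 carbonyl), and C5 settles as the trans ring fusion by enamine/iminium equilibration; closest known reaction types: enantioselective iminium-ion trapping of photochemically generated α-oxy radicals to form quaternary carbons, decatungstate hydrogen-atom-transfer Giese additions and the Hajos–Parrish enamine aldol.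

Step 8
Reactants: 12 (1S,4R,5R,10R)-10-[(tert-butyldimethylsilyl)oxy]-4-hydroxydauc-8-en-6-one
Product: 13 (1S,4R,5S,6S,10R)-10-[(tert-butyldimethylsilyl)oxy]dauc-8-ene-4,6-diol
Conditions: Me4NBH(OAc)3 (5 equiv), MeCN–AcOH 1:1, −30 °C
Reagents that add atoms: none
Why: Evans–Saksena reduction: the C4 hydroxyl exchanges onto boron and delivers hydride intramolecularly to the C6 carbonyl from its own (β) face, giving the anti-1,3-diol, i.e. the 6α (6S) carbinol.

Step 9
Reactants: 13 (1S,4R,5S,6S,10R)-10-[(tert-butyldimethylsilyl)oxy]dauc-8-ene-4,6-diol; 14 4-methoxybenzoyl chloride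
Product: 15 (1S,4R,5S,6S,10R)-10-[(tert-butyldimethylsilyl)oxy]-4-hydroxydauc-8-en-6-yl 4-methoxybenzoate
Conditions: 14 (1.5 equiv), DMAP (0.2 equiv), pyridine, CH2Cl2, 0 → 25 °C
Reagents that add atoms: none
Why: DMAP-catalysed acylation reaches only the secondary C6 hydroxyl, because the C4 hydroxyl is tertiary and the C10 oxygen is silylated; no stereocentre is touched.

Step 10
Reactants: 15 (1S,4R,5S,6S,10R)-10-[(tert-butyldimethylsilyl)oxy]-4-hydroxydauc-8-en-6-yl 4-methoxybenzoate
Product: 16 (1S,4R,5S,6S,10R)-4,10-dihydroxydauc-8-en-6-yl 4-methoxybenzoate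
Conditions: HF·pyridine, pyridine–THF, 0 → 25 °C
Reagents that add atoms: none
Why: Fluoride-mediated Si–O cleavage under buffered, non-basic conditions frees the C10 hydroxyl without acyl migration or ionisation of the allylic alcohol.

## Compound list

1 | geranial, (2E)-3,7-dimethylocta-2,6-dienal | CC(C)=CCC/C(C)=C/C=O | starting material
2 | ethyl 4-bromo-3-methylbut-2-enoate (E/Z mixture) | CCOC(=O)C=C(C)CBr | starting material
3 | ethyl (2Z,6E)-5-hydroxy-3,7,11-trimethyldodeca-2,6,10-trienoate (racemic, present as its zinc alkoxide) | CCOC(=O)/C=C(C)\CC(O)/C=C(\C)CCC=C(C)C | intermediate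
4 | rac-6-[(1E)-2,6-dimethylhepta-1,5-dien-1-yl]-4-methyl-5,6-dihydro-2H-pyran-2-one | CC1=CC(=O)OC(C1)/C=C(\C)CCC=C(C)C | intermediate
5 | rac-(2Z,6E)-3,7,11-trimethyldodeca-2,6,10-triene-1,5-diol | OC/C=C(C)\CC(O)/C=C(\C)CCC=C(C)C | intermediate
6 | rac-(2Z,6E)-1-[(tert-butyldimethylsilyl)oxy]-3,7,11-trimethyldodeca-2,6,10-trien-5-ol | CC(C)(C)[Si](C)(C)OC/C=C(C)\CC(O)/C=C(\C)CCC=C(C)C | intermediate
7 | (2Z,6E)-1-[(tert-butyldimethylsilyl)oxy]-3,7,11-trimethyldodeca-2,6,10-trien-5-one | CC(C)(C)[Si](C)(C)OC/C=C(C)\CC(=O)/C=C(\C)CCC=C(C)C | intermediate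
8 | rac-(2Z,6E)-1-[(tert-butyldimethylsilyl)oxy]-9-(3,3-dimethyloxiran-2-yl)-3,7-dimethylnona-2,6-dien-5-one | CC(C)(C)[Si](C)(C)OC/C=C(C)\CC(=O)/C=C(\C)CCC1OC1(C)C | intermediate
9 | (2Z,6E)-1-[(tert-butyldimethylsilyl)oxy]-3,7,11-trimethyldodeca-2,6-diene-5,10-dione | CC(C)(C)[Si](C)(C)OC/C=C(C)\CC(=O)/C=C(\C)CCC(=O)C(C)C | intermediate
10 | iminium ion of 9 at chain C5 with trans-2-(9H-carbazol-9-yl)cyclohexan-1-amine (configuration of the amine not encoded in the SMILES of 10 and 11) | CC(C)(C)[Si](C)(C)OC/C=C(C)\CC(=[NH+]C1CCCCC1n1c2ccccc2c2ccccc12)/C=C(\C)CCC(=O)C(C)C | intermediate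
11 | ring-A enamine: cyclohepta-1,4-dienyl amine with the quaternary carbon (S) and the silyloxy carbon (R) in place, keto side chain still open | CC(C)C(=O)CC[C@@]1(C)C=C(NC2CCCCC2n2c3ccccc3c3ccccc23)CC(C)=C[C@H]1O[Si](C)(C)C(C)(C)C | intermediate
12 | (1S,4R,5R,10R)-10-[(tert-butyldimethylsilyl)oxy]-4-hydroxydauc-8-en-6-one (1β-CH3, 4β-OH, 5α-H, 10α-OSi, trans-fused) | O=C2CC(C)=C[C@@H](O[Si](C)(C)C(C)(C)C)[C@@]3(C)CC[C@@](O)(C(C)C)[C@H]23 | intermediate
13 | (1S,4R,5S,6S,10R)-10-[(tert-butyldimethylsilyl)oxy]dauc-8-ene-4,6-diol (6α-OH) | O[C@H]2CC(C)=C[C@@H](O[Si](C)(C)C(C)(C)C)[C@@]3(C)CC[C@@](O)(C(C)C)[C@H]23 | intermediate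
14 | 4-methoxybenzoyl chloride | COc1ccc(cc1)C(Cl)=O | starting material
15 | (1S,4R,5S,6S,10R)-10-[(tert-butyldimethylsilyl)oxy]-4-hydroxydauc-8-en-6-yl 4-methoxybenzoate | COc1ccc(C(=O)O[C@H]2CC(C)=C[C@@H](O[Si](C)(C)C(C)(C)C)[C@@]3(C)CC[C@@](O)(C(C)C)[C@H]23)cc1 | intermediate
16 | (1S,4R,5S,6S,10R)-4,10-dihydroxydauc-8-en-6-yl 4-methoxybenzoate (4β,10α-dihydroxy-6α-acyloxy, 5α-H, 1β-CH3) | COc1ccc(C(=O)O[C@H]2CC(C)=C[C@@H](O)[C@@]3(C)CC[C@@](O)(C(C)C)[C@H]23)cc1 | target

## Step count and weak points

Total steps: 10. Longest linear sequence: 10 (1 → 16).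

Steps most likely to fail:

Step 7. The cascade is untested. The 7-endo addition of a stabilised allyl radical to a fully substituted β-carbon may be slow. The skipped 2,3-olefin can drift into conjugation through the dienamine. Enantioselectivity, the C10 configuration and the trans ring fusion all rest on transition-state arguments. The fallback sets out from 9 and returns at 12 by taking the two ring closures apart. Irradiation of 9 with (n-Bu4N)4[W10O32] alone (MeCN, 390 nm, no amine) gives, by neutral Giese closure of ring A, the monocyclic diketone rac-4-[(tert-butyldimethylsilyl)oxy]-3,6-dimethyl-3-(4-methyl-3-oxopentyl)cyclohept-5-en-1-one F1 (silyloxy trans to the ring methyl). Ring B is then closed in a separate equilibrating amine aldol (pyrrolidine, AcOH, 40 °C), which lets retro-aldol and enolisation settle the trans-fused, hydrogen-bonded ketol. The racemic 12 obtained this way is separated on a chiral stationary phase before step 8.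

Step 6. The Lewis acid can strip the allylic silyl ether, move the 2,3-olefin into conjugation, or give the aldehyde by alkyl instead of hydride shift. The fallback sets out from 8 and returns at 9, replacing the rearrangement by a C–C disconnection. H5IO6 (THF–H2O, 0 °C) cleaves the epoxide to (4E,8Z)-10-[(tert-butyldimethylsilyl)oxy]-4,8-dimethyl-6-oxodeca-4,8-dienal F2. i-PrMgCl (1.05 equiv, THF, −78 °C) adds selectively to the aldehyde to give rac-(2Z,6E)-1-[(tert-butyldimethylsilyl)oxy]-10-hydroxy-3,7,11-trimethyldodeca-2,6-dien-5-one F3. Dess–Martin periodinane (NaHCO3, CH2Cl2) oxidises F3 to 9.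

Step 8. Directed delivery from a hindered tertiary hydroxyl next to the bulky C10 silyl ether may be slow or unselective. The fallback sets out from 12 and returns at 15, bypassing 13 and step 9. An Evans–Tishchenko reduction with 4-methoxybenzaldehyde (4 equiv) and SmI2 (0.3 equiv) in THF at −10 °C sets the anti (6α) carbinol by intramolecular hydride transfer and leaves the acyl group on the tertiary oxygen, as (1S,4R,5S,6S,10R)-10-[(tert-butyldimethylsilyl)oxy]-6-hydroxydauc-8-en-4-yl 4-methoxybenzoate F4. DBU (toluene, 60 °C) then drives the 1,3 O→O acyl shift to the less hindered secondary oxygen, giving 15.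

Further compounds
F1 | step 7 | rac-4-[(tert-butyldimethylsilyl)oxy]-3,6-dimethyl-3-(4-methyl-3-oxopentyl)cyclohept-5-en-1-one (one enantiomer drawn) | CC(C)C(=O)CC[C@@]1(C)CC(=O)CC(C)=C[C@H]1O[Si](C)(C)C(C)(C)C
F2 | step 6 | (4E,8Z)-10-[(tert-butyldimethylsilyl)oxy]-4,8-dimethyl-6-oxodeca-4,8-dienal | CC(C)(C)[Si](C)(C)OC/C=C(C)\CC(=O)/C=C(\C)CCC=O
F3 | step 6 | rac-(2Z,6E)-1-[(tert-butyldimethylsilyl)oxy]-10-hydroxy-3,7,11-trimethyldodeca-2,6-dien-5-one | CC(C)(C)[Si](C)(C)OC/C=C(C)\CC(=O)/C=C(\C)CCC(O)C(C)C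
F4 | step 8 | (1S,4R,5S,6S,10R)-10-[(tert-butyldimethylsilyl)oxy]-6-hydroxydauc-8-en-4-yl 4-methoxybenzoate | O[C@H]2CC(C)=C[C@@H](O[Si](C)(C)C(C)(C)C)[C@@]3(C)CC[C@@](OC(=O)c4ccc(OC)cc4)(C(C)C)[C@H]23
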